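**Retrosynthetic overview**
- The depside aryl ester C–O bond is cut last, giving a free 5-chloro-2,4-dihydroxy-3,6-dimethylbenzoic acid and a free 4-hydroxy-2-methoxy-3,5,6-trimethylbenzoate phenol; they are joined without protecting groups.
- The acid half comes from methyl 2,4-dihydroxy-3,6-dimethylbenzoate (atraric acid, a bulk fragrance chemical) by C5 chlorination and ester cleavage.
- The phenol half comes from the same ester by 4-O-benzylation/2-O-methylation, C5 formylation, and one hydrogenation that turns CHO into CH3 and frees the 4-OH.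
- No ring is formed: both benzene rings are carried in intact from atraric acid; the phenol ring is elaborated first, the acid ring second, and they are joined last.

Assumption: the target has no stereocentre and is achiral, so "single enantiomer" requires no stereocontrol.

**Step 1**
Reactants: 1 methyl 2,4-dihydroxy-3,6-dimethylbenzoate (atraric acid)
Product: 3 methyl 4-(benzyloxy)-2-methoxy-3,6-dimethylbenzoate, via monobenzyl ether 2 (not isolated)
Conditions: BnBr (1.05 equiv), K2CO3, acetone, reflux; then Me2SO4 (2 equiv), K2CO3, reflux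
Reagents that add atoms: benzyl bromide BrCc1ccccc1; dimethyl sulfate COS(=O)(=O)OC
Why: Williamson etherification takes the free 4-OH first because the 2-OH is hydrogen-bonded to the ester and flanked by CO2Me and CH3, so one equivalent of BnBr gives 2, and the remaining chelated OH is then forced with Me2SO4 in the same flask; no stereocentre is formed.

**Step 2**
Reactants: 3 methyl 4-(benzyloxy)-2-methoxy-3,6-dimethylbenzoate
Product: 4 methyl 4-(benzyloxy)-5-formyl-2-methoxy-3,6-dimethylbenzoate
Conditions: Cl2CHOMe (1.5 equiv), TiCl4 (2.2 equiv), CH2Cl2, −78 → 0 °C; then ice-water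
Reagents that add atoms: dichloromethyl methyl ether COC(Cl)Cl; water O
Why: Rieche formylation (electrophilic aromatic substitution) can only occur at C5, the single free ring position, which is ortho to the benzyloxy and para to the methoxy group, and hydrolysis of the α-chloro ether gives the aldehyde.

**Step 3**
Reactants: 4 methyl 4-(benzyloxy)-5-formyl-2-methoxy-3,6-dimethylbenzoate
Product: 5 methyl 4-hydroxy-2-methoxy-3,5,6-trimethylbenzoate
Conditions: H2 (3 atm), 10% Pd/C, AcOH, cat. HCl, 40 °C
Reagents that add atoms: none
Why: Catalytic hydrogenolysis removes the benzyl ether and, in acid, reduces the ortho-hydroxybenzaldehyde through the benzylic alcohol to the methyl group in the same operation, while the hindered methyl ester and the aryl methyl ether are inert.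

**Step 4**
Reactants: 1 methyl 2,4-dihydroxy-3,6-dimethylbenzoate (atraric acid)
Product: 7 5-chloro-2,4-dihydroxy-3,6-dimethylbenzoic acid, via chloro ester 6 (not isolated)
Conditions: SO2Cl2 (1.02 equiv), Et2O, 0 °C → rt; evaporate; conc. H2SO4, 0 °C → rt; pour onto ice, filter cold
Reagents that add atoms: sulfuryl chloride ClS(Cl)(=O)=O; water O
Why: Electrophilic chlorination hits the only free position C5 (ortho to 4-OH, para to 2-OH) while the carboxyl is still an ester, which avoids chlorodecarboxylation, and the 2,6-disubstituted ester is then cleaved by the AAC1 path (acylium ion in concentrated H2SO4, trapped by water on the ice quench) at a temperature where the acid does not decarboxylate.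

**Step 5**
Reactants: 7 5-chloro-2,4-dihydroxy-3,6-dimethylbenzoic acid; 5 methyl 4-hydroxy-2-methoxy-3,5,6-trimethylbenzoate
Product: 10 methyl 4-[(5-chloro-2,4-dihydroxy-3,6-dimethylbenzoyl)oxy]-2-methoxy-3,5,6-trimethylbenzoate, via bis-trifluoroacetylated mixed anhydride 8 (not isolated), via depside 4-O-trifluoroacetate 9 (not isolated)
Conditions: 7, TFAA (2.3 equiv), CH2Cl2–toluene, 0 °C → rt, 1 h; added over 2 h to 5 (1.5 equiv) in toluene, rt, 12 h; then MeOH, rt, 30 min; aq. NaHCO3 wash
Reagents that add atoms: none
Why: Proposed new method: a protecting-group-free depside esterification in which trifluoroacetic anhydride acts twice, turning the CO2H of 7 into the acyl trifluoroacetate and capping the donor's own 4-OH as an aryl trifluoroacetate (8); the mixed anhydride ionises to a 2,6-disubstituted, ortho-OH-stabilised acylium ion that is linear at carbon and so tolerates the tetra-ortho-substituted junction, and the phenol of 5, kept in excess by inverse slow addition, is the only competent nucleophile because the chelated 2-OH of 7 is hindered, the 4-oxygen is masked and electron-poor, and both rings are fully substituted so no Friedel–Crafts C-acylation is possible; the O-trifluoroacetate of 9 is methanolysed in the quench while the four-fold ortho-shielded depside ester survives; the closest known reaction type is the TFAA-promoted mixed-anhydride (acylium) esterification of hindered benzoic acids with hindered phenols, used for depsides so far only with O-benzylated acids.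

**Compound list**
1 | methyl 2,4-dihydroxy-3,6-dimethylbenzoate (atraric acid) | COC(=O)c1c(C)cc(O)c(C)c1O | starting material
2 | methyl 4-(benzyloxy)-2-hydroxy-3,6-dimethylbenzoate | COC(=O)c1c(C)cc(OCc2ccccc2)c(C)c1O | intermediate
3 | methyl 4-(benzyloxy)-2-methoxy-3,6-dimethylbenzoate | COC(=O)c1c(C)cc(OCc2ccccc2)c(C)c1OC | intermediate
4 | methyl 4-(benzyloxy)-5-formyl-2-methoxy-3,6-dimethylbenzoate | COC(=O)c1c(C)c(C=O)c(OCc2ccccc2)c(C)c1OC | intermediate
5 | methyl 4-hydroxy-2-methoxy-3,5,6-trimethylbenzoate | COC(=O)c1c(C)c(C)c(O)c(C)c1OC | intermediate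
6 | methyl 5-chloro-2,4-dihydroxy-3,6-dimethylbenzoate | COC(=O)c1c(C)c(Cl)c(O)c(C)c1O | intermediate
7 | 5-chloro-2,4-dihydroxy-3,6-dimethylbenzoic acid | OC(=O)c1c(C)c(Cl)c(O)c(C)c1O | intermediate
8 | 5-chloro-2-hydroxy-3,6-dimethyl-4-(trifluoroacetoxy)benzoic trifluoroacetic anhydride | O=C(OC(=O)C(F)(F)F)c1c(C)c(Cl)c(OC(=O)C(F)(F)F)c(C)c1O | intermediate
9 | methyl 4-{[5-chloro-2-hydroxy-3,6-dimethyl-4-(trifluoroacetoxy)benzoyl]oxy}-2-methoxy-3,5,6-trimethylbenzoate | COC(=O)c1c(C)c(C)c(OC(=O)c2c(C)c(Cl)c(OC(=O)C(F)(F)F)c(C)c2O)c(C)c1OC | intermediate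
10 | methyl 4-[(5-chloro-2,4-dihydroxy-3,6-dimethylbenzoyl)oxy]-2-methoxy-3,5,6-trimethylbenzoate (CNP0231767.0) | COC(=O)c1c(C)c(C)c(OC(=O)c2c(C)c(Cl)c(O)c(C)c2O)c(C)c1OC | target

**Total step count:** 5
**Longest linear sequence:** 4 (steps 1, 2, 3, 5 from compound 1)

**Steps most likely to fail**

Step 5 (the proposed new coupling). The risk is self-condensation of 7 through its own 4-OH, or trifluoroacetylation of 5 instead of acylation. The fallback uses known chemistry only. It sets out from chloro ester 6 (isolated by stopping step 4 after the chlorination) and from phenol 5, and comes back at target 10. Ester 6 is dibenzylated (BnBr, K2CO3, DMF, 60 °C) to methyl 2,4-bis(benzyloxy)-5-chloro-3,6-dimethylbenzoate F4. This is saponified (KOH, DMSO–H2O, 90 °C; the O-benzylated acid no longer decarboxylates) to 2,4-bis(benzyloxy)-5-chloro-3,6-dimethylbenzoic acid F5. F5 is coupled with 5 under standard TFAA/toluene conditions to methyl 4-{[2,4-bis(benzyloxy)-5-chloro-3,6-dimethylbenzoyl]oxy}-2-methoxy-3,5,6-trimethylbenzoate F6. Hydrogenolysis (H2 1 atm, Pd/C, EtOAc, rt, stopped after 2 equiv H2 to keep the aryl chloride) then gives 10.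

Step 4 (ester cleavage stage). The risk is incomplete ionisation of the ester in H2SO4 or decarboxylation of the electron-rich acid on work-up. The fallback sets out from chloro ester 6 and comes back at acid 7. Ester 6 is boiled with aqueous NaOH under N2, so that saponification and decarboxylation run to completion on purpose, giving 4-chloro-2,5-dimethylbenzene-1,3-diol F3. The carboxyl group is then put back at the only free ring position, ortho to OH, by chelation-controlled carboxylation with methyl magnesium carbonate (DMF, 120 °C; cold dilute HCl), giving 7.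

Step 2 (Rieche formylation). The risk is a sluggish reaction at the crowded C5 or loss of the benzyl ether to TiCl4. The fallback sets out from 3 and comes back at phenol 5, replacing formylation/hydrogenolysis by cross-coupling. Compound 3 is brominated at C5 (NBS, MeCN, rt) to methyl 4-(benzyloxy)-5-bromo-2-methoxy-3,6-dimethylbenzoate F1. The bromide is exchanged for methyl by Suzuki–Miyaura coupling (trimethylboroxine, Pd(OAc)2/SPhos, K3PO4, toluene–H2O, 100 °C) to give methyl 4-(benzyloxy)-2-methoxy-3,5,6-trimethylbenzoate F2. Plain hydrogenolysis (H2, Pd/C, EtOAc, rt) then gives 5.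

**Further compounds**
F1 | step 2 | methyl 4-(benzyloxy)-5-bromo-2-methoxy-3,6-dimethylbenzoate | COC(=O)c1c(C)c(Br)c(OCc2ccccc2)c(C)c1OC
F2 | step 2 | methyl 4-(benzyloxy)-2-methoxy-3,5,6-trimethylbenzoate | COC(=O)c1c(C)c(C)c(OCc2ccccc2)c(C)c1OC
F3 | step 4 | 4-chloro-2,5-dimethylbenzene-1,3-diol | Cc1cc(O)c(C)c(O)c1Cl
F4 | step 5 | methyl 2,4-bis(benzyloxy)-5-chloro-3,6-dimethylbenzoate | COC(=O)c1c(C)c(Cl)c(OCc2ccccc2)c(C)c1OCc3ccccc3
F5 | step 5 | 2,4-bis(benzyloxy)-5-chloro-3,6-dimethylbenzoic acid | OC(=O)c1c(C)c(Cl)c(OCc2ccccc2)c(C)c1OCc3ccccc3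
F6 | step 5 | methyl 4-{[2,4-bis(benzyloxy)-5-chloro-3,6-dimethylbenzoyl]oxy}-2-methoxy-3,5,6-trimethylbenzoate | COC(=O)c1c(C)c(C)c(OC(=O)c2c(C)c(Cl)c(OCc3ccccc3)c(C)c2OCc4ccccc4)c(C)c1OC
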